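- A small charge, 0.050 M of starting complex fed over 40 s, met 3.00 equiv of incoming ligand and differing amounts of scavenger, and I wanted the part reacted at 25 min.

all flasks: starting complex 0.050 M (fed, over 40 s)
- amber: incoming ligand 3 equiv; scavenger 1.2 equiv; run made earlier
- red: incoming ligand 3 equiv; scavenger 5 equiv; run made earlier
- midnight: incoming ligand 3.00 equiv; scavenger 1.00 equiv; time 25 min
- dusk: incoming ligand 3.00 equiv; scavenger 2.00 equiv; time 25 min
- noon: incoming ligand 3.00 equiv; scavenger 4.00 equiv; time 25 min

| run | time / min | starting complex / % | complex with three exchanged / % |
|---|---|---|---|
| amber | 1.00 | 89.1 | 0 |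
| amber | 2.50 | 66.3 | 0.3 |
| amber | 5.00 | 43.6 | 4.7 |
| amber | 12.0 | 16.3 | 19.4 |
| red | 1.00 | 87.3 | 0.8 |
| red | 2.50 | 66.6 | 0.9 |
| red | 5.00 | 40.3 | 3.7 |
| red | 12.0 | 16.1 | 19.5 |

(standard deviation of a reading: 1 percentage point)



* part of the starting complex that has reacted at the end, midnight
* part of the starting complex that has reacted at the end, dusk
* part of the starting complex that has reacted at the end, noon
* what raising the equivalents of scavenger from its lowest to its highest value here does to the part of the starting complex that has reacted (changes below 5 percentage points count as none) (no change / it falls / it rises)

- My bench rule was to freeze the incoming ligand at its charge and treat the loss of starting complex as pseudo-first-order.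
- From the amber run, between 1.00 min and 12.0 min, I read the time constant τ, the time in which the starting complex left falls by a factor e at a given ligand charge, as 6.48 min; the red run reads 6.51 min.
- The feed was shorter than τ, so I counted it as a lag of half its length. My reckoning for 25 min left 2.22 %, which is 97.8 % reacted.
- The frozen ligand may already have been slipping: amber's τ read from 5.00 min to 12.0 min was 7.11 min, longer than the whole-run value, though these are readings with their scatter.
- The border I watched was the scavenger. I supposed that it takes up leaving ligand one for one, and counted one leaving ligand per starting complex lost and two more per complex with three exchanged. At amber's last reading, that count over its scavenger charge was 1.02. The runs therefore stop about where the amber scavenger is matched, while midnight holds 1.00 equiv.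
- The forecast gave 94.5 % for midnight, 95 % for dusk and 95 % for noon, with no change, on the ground "so scavenger has no visible kinetic role there". Its figures stand below mine.
- The flasks gave 95.9 % for midnight, 96.8 % for dusk and 96.8 % for noon: no change, a shift of 0.85 percentage points.

    scavenger + leaving ligand → scavenged by-product (k = 16.0 M⁻¹ s⁻¹)
    starting complex + complex with two exchanged → side product (k = 0.175 M⁻¹ s⁻¹)
    complex with one exchanged + incoming ligand → leaving ligand + complex with two exchanged (k = 0.00747 M⁻¹ s⁻¹)
    starting complex + incoming ligand → leaving ligand + complex with one exchanged (k = 0.0231 M⁻¹ s⁻¹)
    leaving ligand + incoming ligand ⇌ idle adduct, settled at all times (K = 21.0 M⁻¹)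
    complex with two exchanged + incoming ligand → leaving ligand + complex with three exchanged (k = 0.129 M⁻¹ s⁻¹)

- In midnight at 3.55 min, the first exchange used incoming ligand 4.1 times as fast as the second. At 25.0 min, midnight held 47.1 % as complex with one exchanged against 35.5 % as complex with three exchanged.
- For a neighbour flask, midnight with 1.80 equiv of incoming ligand, I stretched τ by the ratio of charges to 10.8 min, which leaves 10.2 % and so 89.8 % reacted. The computed flask reached 85.9 %.

(All runs were computed with constants of no real substance, and the scatter is random.)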